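Marchantin C is cut at the bond between C4 of ring A and the neighbouring carbon of the A–D ethano bridge. That carbon is carried as the acylium ion of a ring D arylacetic acid, so a single Friedel–Crafts acylation forms the bond and closes the 18-membered ring. The step exploits the C4–H of ring A, para to the C1 methoxy oxygen and meta to the C2 aryloxy oxygen, without prior functionalisation of that carbon. The precursor is the open A–B–C–D chain ending in CH2CO2H. Its ring C oxygen is worn as an acetate, because C4′–H and C6′–H of a ring C anisole would rival ring A in intermolecular acylation.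

Key step: step 8

Remark on stereochemistry: the target has no stereocentre and its SMILES carries no descriptor. The macrocycle is assumed to be conformationally mobile at room temperature, so it is made as one achiral compound and no step controls configuration.

Atom labels:
- Ring A: C1 (OMe, later OH), C2 (O to ring B), C4 (bridge carbon).
- Ring B: 1,4-phenylene.
- Ring C: C1′ (CH2), C2′ (O to ring D), C3′ (O), C4′–C6′ (H).
- Ring D: 1,3-phenylene.

Step 1
Reactants: 1 guaiacol (2-methoxyphenol); 2 4-fluorobenzaldehyde
Product: 3 4-(2-methoxyphenoxy)benzaldehyde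
Conditions: K2CO3, DMF, 120 °C
Reagents that add atoms: none
Why: SNAr (addition–elimination), in which the para-formyl group stabilises the Meisenheimer adduct and fluoride leaves readily, so potassium guaiacolate should give the A–B diaryl ether cleanly.

Step 2
Reactants: 3 4-(2-methoxyphenoxy)benzaldehyde
Product: 4 [4-(2-methoxyphenoxy)phenyl]methanol
Conditions: NaBH4, MeOH, 0 °C
Reagents that add atoms: none
Why: Borohydride reduction of an aromatic aldehyde, to which the methyl and diaryl ethers are inert.

Step 3
Reactants: 4 [4-(2-methoxyphenoxy)phenyl]methanol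
Product: 5 [4-(2-methoxyphenoxy)benzyl]triphenylphosphonium bromide
Conditions: PPh3·HBr, MeCN, reflux
Reagents that add atoms: triphenylphosphine hydrobromide, [Br-].c1ccc(cc1)[PH+](c1ccccc1)c1ccccc1
Why: Direct phosphonium salt formation from a benzylic alcohol (SN1-type substitution), helped by the para-aryloxy group that stabilises the benzylic cation, so no separate bromide is needed.

Step 4
Reactants: 6 2-fluoro-3-hydroxybenzaldehyde
Product: 7 3-(benzyloxy)-2-fluorobenzaldehyde
Conditions: BnBr, K2CO3, DMF, rt
Reagents that add atoms: benzyl bromide, BrCc1ccccc1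
Why: Williamson ether synthesis; benzyl keeps the ring from becoming a phenoxide that would block the next SNAr, survives base and ylide, and is removed in the hydrogenation of step 7 at no extra cost.

Step 5
Reactants: 7 3-(benzyloxy)-2-fluorobenzaldehyde; 8 3-hydroxyphenylacetic acid
Product: 9 2-{3-[2-(benzyloxy)-6-formylphenoxy]phenyl}acetic acid
Conditions: K2CO3 (3 equiv), DMAc, 110 °C, N2; then 1 M HCl
Reagents that add atoms: none
Why: SNAr at the C–F bond activated by the ortho-formyl group; the phenoxide of the dianion is the only competent nucleophile, the carboxylate form keeps the benzylic CH2 too weakly acidic for Knoevenagel-type condensation with the aldehyde, and copper-mediated arylation of a hindered, hydrogen-bonded 2-hydroxybenzaldehyde is avoided.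

Step 6
Reactants: 5 [4-(2-methoxyphenoxy)benzyl]triphenylphosphonium bromide; 9 2-{3-[2-(benzyloxy)-6-formylphenoxy]phenyl}acetic acid
Product: 11 2-{3-[2-(benzyloxy)-6-{2-[4-(2-methoxyphenoxy)phenyl]ethenyl}phenoxy]phenyl}acetic acid (E/Z mixture), via phosphonium ylide 10 (not isolated)
Conditions: KOtBu (2.3 equiv), THF–DMF (4:1), 0 °C → rt; then 1 M HCl
Reagents that add atoms: none
Why: Wittig olefination of a non-enolisable aldehyde with a semi-stabilised benzylide; one extra equivalent of base holds the acid as its carboxylate, the alkene geometry is irrelevant because both isomers converge in step 7, and acid–base extraction should remove the phosphine oxide.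

Step 7
Reactants: 11 stilbene acid (E/Z mixture)
Product: 13 2-{3-[2-(acetyloxy)-6-{2-[4-(2-methoxyphenoxy)phenyl]ethyl}phenoxy]phenyl}acetic acid, via phenol acid 12 (not isolated)
Conditions: H2 (1 atm), 10% Pd/C, EtOAc, rt; filter; then Ac2O, pyridine, rt; H2O
Reagents that add atoms: acetic anhydride, CC(=O)OC(C)=O
Why: Heterogeneous catalytic hydrogenation saturates both alkene isomers and hydrogenolyses the benzyl ether in one operation, and O-acetylation of the freed phenol in the filtrate (any mixed anhydride at the acid is hydrolysed on quenching) installs the electron-poor group that switches ring C off.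

Step 8
Reactants: 13 seco arylacetic acid (ring A OMe, ring C OAc)
Product: 15 macrocyclic deoxybenzoin ketone (18-membered ring; C=O on the bridge carbon bonded to ring A C4; ring A OMe, ring C OAc), via acyl trifluoroacetate 14 (not isolated)
Conditions: TFAA (2 equiv), CH2Cl2, rt, 30 min; added over 12 h to TfOH (5 equiv) in CH2Cl2, rt (1 mM final); aq NaHCO3
Reagents that add atoms: none
Why: TFAA converts the acid into acyl trifluoroacetate 14, which does not acylate any ring of the molecule on its own and can wait in the syringe; on entering the TfOH solution it ionises (via the acyl triflate) to the arylacetyl cation, C4 of ring A adds to it, and the Wheland intermediate loses the C4 proton to give the aryl ketone. This is an intramolecular Friedel–Crafts acylation through a mixed anhydride under Brønsted-acid promotion, routine for five- to seven-membered rings and known under high dilution for large-ring aryl and thienyl ketones. The 18-membered ring closes in a formal 18-exo-dig mode (the C≡O+ bond stays outside the new ring), ring A becomes meta-bridged through C2 and C4, and slow addition into a fast reaction keeps the free electrophile well below the effective molarity of the closure. No stereocentre is created. One of fifteen aromatic C–H bonds must react: C4–H of ring A lies para to the only alkoxy donor in 13, C5–H is para only to the weaker aryloxy oxygen whose lone pair is shared with ring B, C6–H is ortho to OMe and would force that group into the cavity, the open sites of rings B and D are merely ortho to a diaryl ether oxygen or flanked by the side chain, and ring C is deactivated by its acetate and reachable only through a badly strained nine-membered metacyclophane. Product 15 carries an acylated ring A and an acetylated ring C, so it should accumulate in the flask without intercepting fresh acylium ion, and the meta-aryloxybenzyl cation is too poorly stabilised for decarbonylation to compete.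

Step 9
Reactants: 15 macrocyclic deoxybenzoin ketone
Product: 17 ring A O-methyl, ring C O-acetyl marchantin C, via benzylic alcohol 16 (not isolated)
Conditions: Et3SiH (5 equiv), TFA–CH2Cl2 (1:1), 0 °C → rt
Reagents that add atoms: none
Why: Ionic hydrogenation (Kursanov–Parnes): hydride transfer to the protonated ketone gives carbinol 16, which ionises to a cation stabilised by the para-methoxy group and takes a second hydride, while the acetate, the ethers and the still deactivated ring C are untouched.

Step 10
Reactants: 17 ring A O-methyl, ring C O-acetyl marchantin C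
Product: 18 marchantin C
Conditions: BBr3 (5 equiv), CH2Cl2, −78 °C → rt; then MeOH, reflux
Reagents that add atoms: none
Why: Lewis-acid cleavage of the aryl methyl ether with BBr3, followed by methanolysis of the boron aryloxides and of any remaining aryl acetate by the HBr/MeOH formed on quenching, should free both phenols while the diaryl ethers stay intact.

Compound list
1 | guaiacol | COc1ccccc1O | starting material
2 | 4-fluorobenzaldehyde | O=Cc1ccc(F)cc1 | starting material
3 | 4-(2-methoxyphenoxy)benzaldehyde | COc1ccccc1Oc1ccc(C=O)cc1 | intermediate
4 | [4-(2-methoxyphenoxy)phenyl]methanol | COc1ccccc1Oc1ccc(CO)cc1 | intermediate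
5 | [4-(2-methoxyphenoxy)benzyl]triphenylphosphonium bromide | COc1ccccc1Oc1ccc(C[P+](c2ccccc2)(c2ccccc2)c2ccccc2)cc1.[Br-] | intermediate
6 | 2-fluoro-3-hydroxybenzaldehyde | O=Cc1cccc(O)c1F | starting material
7 | 3-(benzyloxy)-2-fluorobenzaldehyde | O=Cc1cccc(OCc2ccccc2)c1F | intermediate
8 | 3-hydroxyphenylacetic acid | OC(=O)Cc1cccc(O)c1 | starting material
9 | 2-{3-[2-(benzyloxy)-6-formylphenoxy]phenyl}acetic acid | O=Cc1cccc(OCc2ccccc2)c1Oc1cccc(CC(=O)O)c1 | intermediate
10 | [4-(2-methoxyphenoxy)benzylidene]triphenylphosphorane (formed in the flask) | COc1ccccc1Oc1ccc(C=P(c2ccccc2)(c2ccccc2)c2ccccc2)cc1 | intermediate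
11 | 2-{3-[2-(benzyloxy)-6-{2-[4-(2-methoxyphenoxy)phenyl]ethenyl}phenoxy]phenyl}acetic acid (E/Z mixture, drawn without alkene descriptor) | COc1ccccc1Oc1ccc(C=Cc2cccc(OCc3ccccc3)c2Oc2cccc(CC(=O)O)c2)cc1 | intermediate
12 | 2-{3-[2-hydroxy-6-{2-[4-(2-methoxyphenoxy)phenyl]ethyl}phenoxy]phenyl}acetic acid (not isolated) | COc1ccccc1Oc1ccc(cc1)CCc1cccc(O)c1Oc1cccc(c1)CC(=O)O | intermediate
13 | 2-{3-[2-(acetyloxy)-6-{2-[4-(2-methoxyphenoxy)phenyl]ethyl}phenoxy]phenyl}acetic acid (precursor of the key step) | COc1ccccc1Oc1ccc(cc1)CCc1cccc(OC(C)=O)c1Oc1cccc(c1)CC(=O)O | intermediate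
14 | mixed anhydride of 13 with trifluoroacetic acid (not isolated) | COc1ccccc1Oc1ccc(cc1)CCc1cccc(OC(C)=O)c1Oc1cccc(c1)CC(=O)OC(=O)C(F)(F)F | intermediate
15 | macrocyclic deoxybenzoin ketone, ring A OMe, ring C OAc (product of the key step) | COc1ccc2cc1Oc1ccc(cc1)CCc1cccc(OC(C)=O)c1Oc1cccc(c1)CC2=O | intermediate
16 | macrocyclic benzylic alcohol, racemic, stereocentre erased in the same step (not isolated) | COc1ccc2cc1Oc1ccc(cc1)CCc1cccc(OC(C)=O)c1Oc1cccc(c1)CC2O | intermediate
17 | ring A O-methyl, ring C O-acetyl marchantin C | COc1ccc2cc1Oc1ccc(cc1)CCc1cccc(OC(C)=O)c1Oc1cccc(c1)CC2 | intermediate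
18 | marchantin C (achiral) | Oc1ccc2cc1Oc1ccc(cc1)CCc1cccc(O)c1Oc1cccc(c1)CC2 | target

Total step count: 10. Longest linear sequence: 8 (steps 1, 2, 3, 6, 7, 8, 9, 10).

Steps most likely to fail

First, step 8.
- **Risk:** Intermolecular acylation may outrun ring closure if the effective molarity is low. The acylium ion may also attack ring A para to the aryloxy oxygen instead of para to the methoxy oxygen.
- **Fallback:** The same bond is closed with a handle on ring A. The sequence sets out from 13 and returns at 16.
- **Sequence:**
  - NIS with catalytic TFA in MeCN iodinates 13 para to its only methoxy group, with a small electrophile and no ring-closure constraint, to give the C4-iodo seco acid F1.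
  - BH3·THF at 0 °C reduces the carboxylic acid in preference to the aryl acetate and gives the iodo alcohol F2.
  - Dess–Martin periodinane gives the iodo arylacetaldehyde F3.
  - A Nozaki–Hiyama–Kishi macrocyclisation (CrCl2, cat. NiCl2, DMF, high dilution) adds the arylchromium species to the aldehyde and gives benzylic alcohol 16.
  - The conditions of step 9 carry 16 on to 17.

Second, step 5.
- **Risk:** The dipotassium salt of the hydroxy acid may dissolve poorly and attack the hindered, alkoxy-flanked C–F bond so slowly that base-induced degradation of the aldehyde takes over.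
- **Fallback:** The acid is masked so that the nucleophile is a soluble mono-phenoxide. The sequence sets out from 8 and returns at 9, at the cost of two extra operations.
- **Sequence:**
  - Fischer esterification (MeOH, cat. H2SO4) gives methyl 3-hydroxyphenylacetate F4.
  - SNAr with 7 (Cs2CO3, DMF, 90 °C) gives methyl 2-{3-[2-(benzyloxy)-6-formylphenoxy]phenyl}acetate F5.
  - LiOH in THF–H2O at rt releases 9.

Third, step 6.
- **Risk:** Proton transfer from the acid and precipitation of its salt may quench the ylide. The ortho-aryloxy aldehyde may also react so sluggishly that the phosphonium salt decays under base.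
- **Fallback:** A more nucleophilic phosphonate carbanion is used in a solvent that dissolves carboxylates. The sequence sets out from 4 and returns at 11.
- **Sequence:**
  - PBr3 in CH2Cl2 gives 4-(2-methoxyphenoxy)benzyl bromide F6.
  - A Michaelis–Arbuzov reaction with P(OEt)3 at 130 °C gives diethyl [4-(2-methoxyphenoxy)benzyl]phosphonate F7.
  - Horner–Wadsworth–Emmons olefination of 9 (KOtBu, 2.3 equiv, DMF, 0 °C → rt) should give 11 as its E isomer, which step 7 accepts unchanged.

Further compounds
F1 | step 8 | 2-{3-[2-(acetyloxy)-6-{2-[4-(5-iodo-2-methoxyphenoxy)phenyl]ethyl}phenoxy]phenyl}acetic acid | COc1ccc(I)cc1Oc1ccc(cc1)CCc1cccc(OC(C)=O)c1Oc1cccc(c1)CC(=O)O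
F2 | step 8 | 2-[3-(2-hydroxyethyl)phenoxy]-3-{2-[4-(5-iodo-2-methoxyphenoxy)phenyl]ethyl}phenyl acetate | COc1ccc(I)cc1Oc1ccc(cc1)CCc1cccc(OC(C)=O)c1Oc1cccc(c1)CCO
F3 | step 8 | 3-{2-[4-(5-iodo-2-methoxyphenoxy)phenyl]ethyl}-2-[3-(2-oxoethyl)phenoxy]phenyl acetate | COc1ccc(I)cc1Oc1ccc(cc1)CCc1cccc(OC(C)=O)c1Oc1cccc(c1)CC=O
F4 | step 5 | methyl 3-hydroxyphenylacetate | COC(=O)Cc1cccc(O)c1
F5 | step 5 | methyl 2-{3-[2-(benzyloxy)-6-formylphenoxy]phenyl}acetate | COC(=O)Cc1cccc(Oc2c(C=O)cccc2OCc2ccccc2)c1
F6 | step 6 | 4-(2-methoxyphenoxy)benzyl bromide | COc1ccccc1Oc1ccc(CBr)cc1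
F7 | step 6 | diethyl [4-(2-methoxyphenoxy)benzyl]phosphonate | CCOP(=O)(Cc1ccc(Oc2ccccc2OC)cc1)OCC
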